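**Retrosynthetic overview**

1. Ring names: ring A is the 4-oxyphenyl on the CH of the seven-membered ring, ring B the resorcinol ring fused to the dihydrofuran, ring C the other resorcinol ring, ring D the 4-hydroxyphenyl on dihydrofuran C2. Ampelopsin B is traced back, through its ring-A pivalate, to an open-chain stilbene whose only rings are the four arenes.
2. One anodic dehydrogenation joins the free ortho carbon of ring B to the styryl carbon next to ring C, and the neighbouring phenol oxygen of ring B to the styryl carbon next to ring D. The seven-membered carbocycle closes first and the dihydrofuran second, in the same operation.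
3. Enabling feature: the 4-hydroxystyryl unit (O–H of ring D conjugated through the ring to the C=C) is a vinylogous phenol. Two-electron oxidation reverses the polarity of its styryl carbon next to ring C, and the (S)-CH(ring A)–CH2 arm ortho to the styryl group on ring C holds the C–H/O–H pair of ring B within reach.
4. The stilbene comes from Suzuki coupling at an aryl triflate of ring C. Five methyl ethers are cleaved just before the key step, while the pivalate stays on ring A to keep that ring inert.
5. The only reagent-controlled stereocentre is set by a chiral phosphoric acid-catalysed Friedel–Crafts reaction of 3,5-dimethoxyphenol with a para-quinone methide built from 4-hydroxybenzaldehyde and 3,5-dimethoxybenzyl chloride. It then directs both new centres.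

Key step: step 7

Assumption: the enantiomer of the phosphoric acid that delivers the (S)-configured centre in step 2 is fixed in a first screen, and the route is written for it (the centre keeps the descriptor S in every later compound because the priority order ring C > ring A > CH2 > H does not change).

**Step 1**
Reactants: 1 4-hydroxybenzaldehyde; 2 3,5-dimethoxybenzyl chloride
Product: 4 1-(4-hydroxyphenyl)-2-(3,5-dimethoxyphenyl)ethanol (racemic), via (3,5-dimethoxybenzyl)magnesium chloride 3 (not isolated)
Conditions: 2 (2.6 equiv), Mg, I2 (cat.), Et2O, 0 °C to rt; then 1, THF, 0 °C to rt; aq NH4Cl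
Reagents that add atoms: none
Why: Grignard addition of the benzylic magnesium reagent to the aldehyde, in which the first equivalent deprotonates the phenol and the second adds to the carbonyl; the carbinol centre is left racemic on purpose because step 2 erases it.

**Step 2**
Reactants: 4 1-(4-hydroxyphenyl)-2-(3,5-dimethoxyphenyl)ethanol; 5 3,5-dimethoxyphenol
Product: 7 (S)-2-[2-(3,5-dimethoxyphenyl)-1-(4-hydroxyphenyl)ethyl]-3,5-dimethoxyphenol, via para-quinone methide 6 (not isolated)
Conditions: TRIP [3,3'-bis(2,4,6-triisopropylphenyl)-1,1'-binaphthyl-2,2'-diyl hydrogen phosphate] (5 mol %, enantiomer selected for the (S) product), 5 (2 equiv), 4 Å MS, CH2Cl2, −20 °C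
Reagents that add atoms: none
Why: Chiral phosphoric acid-catalysed asymmetric Friedel–Crafts alkylation (1,6-addition to an in situ para-quinone methide), in which the acid dehydrates 4 to 6, stays hydrogen-bonded to its carbonyl oxygen and binds the OH of 5 through its phosphoryl oxygen, so that the carbon ortho to that OH is delivered to one enantiotopic face of the exocyclic carbon and sets the (S) centre with ortho regiochemistry.

**Step 3**
Reactants: 7 (S)-2-[2-(3,5-dimethoxyphenyl)-1-(4-hydroxyphenyl)ethyl]-3,5-dimethoxyphenol
Product: 8 4-[(S)-2-(3,5-dimethoxyphenyl)-1-(2-hydroxy-4,6-dimethoxyphenyl)ethyl]phenyl pivalate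
Conditions: PivCl (1.05 equiv), Et3N (1.2 equiv), CH2Cl2, −40 to 0 °C
Reagents that add atoms: pivaloyl chloride, CC(C)(C)C(Cl)=O
Why: Sterically differentiated O-acylation with a bulky acyl chloride, which should esterify the unhindered ring-A phenol and leave the ring-C phenol, shielded by the adjacent branched benzylic centre, free; no stereocentre is touched.

**Step 4**
Reactants: 8 4-[(S)-2-(3,5-dimethoxyphenyl)-1-(2-hydroxy-4,6-dimethoxyphenyl)ethyl]phenyl pivalate
Product: 9 4-[(S)-1-{2,4-dimethoxy-6-[(trifluoromethylsulfonyl)oxy]phenyl}-2-(3,5-dimethoxyphenyl)ethyl]phenyl pivalate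
Conditions: Tf2O (1.3 equiv), pyridine (3 equiv), CH2Cl2, 0 °C
Reagents that add atoms: trifluoromethanesulfonic anhydride, O=S(=O)(OS(=O)(=O)C(F)(F)F)C(F)(F)F
Why: Standard triflation of a phenol, which turns the remaining OH of ring C into a cross-coupling handle on exactly the carbon that must carry the styryl group.

**Step 5**
Reactants: 9 aryl triflate from step 4; 10 (E)-2-(4-methoxyphenyl)vinylboronic acid
Product: 11 4-[(S)-1-{2,4-dimethoxy-6-[(E)-4-methoxystyryl]phenyl}-2-(3,5-dimethoxyphenyl)ethyl]phenyl pivalate
Conditions: 10 (1.5 equiv), Pd(OAc)2 (5 mol %), SPhos (10 mol %), K3PO4 (2 equiv), toluene/H2O 10:1, 70 °C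
Reagents that add atoms: none
Why: Suzuki–Miyaura coupling of an ortho-substituted aryl triflate with an (E)-alkenylboronic acid, which keeps the alkene geometry and leaves the aryl pivalate and the benzylic stereocentre untouched.

**Step 6**
Reactants: 11 pentamethyl ether stilbene from step 5
Product: 12 4-[(S)-1-{2,4-dihydroxy-6-[(E)-4-hydroxystyryl]phenyl}-2-(3,5-dihydroxyphenyl)ethyl]phenyl pivalate
Conditions: BBr3 (10 equiv), CH2Cl2, −78 to 0 °C; then ice-water
Reagents that add atoms: none
Why: Lewis acid cleavage of aryl methyl ethers with BBr3, the usual way to free hydroxystilbenes from their methyl ethers, which should remove all five methyl groups at low temperature while the hindered aryl pivalate and the E-alkene survive and the benzylic centre cannot ionise because ring A is electron-poor.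

**Step 7**
Reactants: 12 open-chain pentaphenol pivalate from step 6
Product: 14 ampelopsin B ring-A pivalate [(S,S,S); trans-dihydrofuran], via seven-membered-ring quinone methide 13 (not isolated)
Conditions: constant-current electrolysis (1 mA cm−2, about 2 F per mole), undivided cell, graphite anode, Pt cathode, Bu4NBF4 (0.1 M), (CF3)2CHOH/CH2Cl2 4:1, 3 mM, 0 °C
Reagents that add atoms: none
Why: Proposed new method: anodic removal of two electrons and one proton from the 4-hydroxystyryl phenol of ring D, the most easily oxidised group of 12, gives an extended quinone methide cation whose charge sits on the styryl carbon next to ring C (polarity reversal of a normally nucleophilic carbon); the free ortho carbon of ring B attacks it in a Friedel–Crafts sense to give quinone methide 13, and the adjacent OH of ring B then adds to the quinone methide carbon next to ring D. The closest known reactions are the oxidative [3+2] couplings of 4-hydroxystilbenes and propenylphenols with phenols, which give trans-2,3-dihydrobenzofurans with chemical oxidants or at an anode, and anodic phenol–arene cross-coupling in (CF3)2CHOH; what is new is the intramolecular, ring-closing mode. The seven-membered carbocycle closes first by 7-exo-trig attack of the arene on the cationic carbon, the dihydrofuran second by 5-exo-trig oxa-1,6-addition to 13. The ring-fusion centre (dihydrofuran C3) is set in the C–C bond formation by the (S) centre already present: 1,3-allylic strain with the ortho OH of ring C keeps its C–H in the plane of ring C and ring A pseudoaxial, so the quinone methide branch has to take the pseudoequatorial position on the side away from ring A, which corresponds to the (S) configuration; the dihydrofuran C2 centre then forms trans to it (S) because the oxygen adds to the planar quinone methide anti to ring C and this addition is reversible. The step needs chemoselective oxidation, site selectivity and suppression of intermolecular coupling: the conjugated hydroxystilbene is oxidised before the resorcinol units, ring B is the only electron-rich ring that can reach the cationic carbon without strain, ipso or ortho attack by ring A is switched off by its electron-withdrawing pivalate, and high dilution with a charge limit of about 2 F per mole disfavours dimers and over-oxidation.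

**Step 8**
Reactants: 14 ampelopsin B ring-A pivalate
Product: 15 ampelopsin B
Conditions: N2H4·H2O (5 equiv), MeOH/THF, rt, argon
Reagents that add atoms: none
Why: Hydrazinolysis of an aryl ester (acyl transfer to an alpha-effect nucleophile), which frees the last phenol under near-neutral, reducing conditions that touch neither the dihydrofuran nor the three benzylic stereocentres.

**Compound list**

1 | 4-hydroxybenzaldehyde | O=Cc1ccc(O)cc1 | starting material
2 | 3,5-dimethoxybenzyl chloride | COc1cc(CCl)cc(OC)c1 | starting material
3 | (3,5-dimethoxybenzyl)magnesium chloride | COc1cc(C[Mg]Cl)cc(OC)c1 | intermediate (not isolated)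
4 | 1-(4-hydroxyphenyl)-2-(3,5-dimethoxyphenyl)ethanol, racemic | COc1cc(CC(O)c2ccc(O)cc2)cc(OC)c1 | intermediate
5 | 3,5-dimethoxyphenol | COc1cc(O)cc(OC)c1 | starting material
6 | 4-[2-(3,5-dimethoxyphenyl)ethylidene]cyclohexa-2,5-dien-1-one (para-quinone methide) | COc1cc(CC=C2C=CC(=O)C=C2)cc(OC)c1 | intermediate (not isolated)
7 | (S)-2-[2-(3,5-dimethoxyphenyl)-1-(4-hydroxyphenyl)ethyl]-3,5-dimethoxyphenol | Oc1ccc([C@H](Cc2cc(OC)cc(OC)c2)c2c(O)cc(OC)cc2OC)cc1 | intermediate
8 | 4-[(S)-2-(3,5-dimethoxyphenyl)-1-(2-hydroxy-4,6-dimethoxyphenyl)ethyl]phenyl pivalate | CC(C)(C)C(=O)Oc1ccc([C@H](Cc2cc(OC)cc(OC)c2)c2c(O)cc(OC)cc2OC)cc1 | intermediate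
9 | 4-[(S)-1-{2,4-dimethoxy-6-[(trifluoromethylsulfonyl)oxy]phenyl}-2-(3,5-dimethoxyphenyl)ethyl]phenyl pivalate | CC(C)(C)C(=O)Oc1ccc([C@H](Cc2cc(OC)cc(OC)c2)c2c(OS(=O)(=O)C(F)(F)F)cc(OC)cc2OC)cc1 | intermediate
10 | (E)-2-(4-methoxyphenyl)vinylboronic acid | COc1ccc(/C=C/B(O)O)cc1 | starting material
11 | 4-[(S)-1-{2,4-dimethoxy-6-[(E)-4-methoxystyryl]phenyl}-2-(3,5-dimethoxyphenyl)ethyl]phenyl pivalate | CC(C)(C)C(=O)Oc1ccc([C@H](Cc2cc(OC)cc(OC)c2)c2c(/C=C/c3ccc(OC)cc3)cc(OC)cc2OC)cc1 | intermediate
12 | 4-[(S)-1-{2,4-dihydroxy-6-[(E)-4-hydroxystyryl]phenyl}-2-(3,5-dihydroxyphenyl)ethyl]phenyl pivalate | CC(C)(C)C(=O)Oc1ccc([C@H](Cc2cc(O)cc(O)c2)c2c(/C=C/c3ccc(O)cc3)cc(O)cc2O)cc1 | intermediate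
13 | seven-membered-ring quinone methide: dibenzo-fused cycloheptadiene with the (S)-CH(4-pivaloyloxyphenyl) centre, a new (S)-CH carrying the (4-oxocyclohexa-2,5-dienylidene)methyl group, and four free resorcinol OH groups | CC(C)(C)C(=O)Oc1ccc([C@@H]2Cc3cc(O)cc(O)c3[C@@H](C=C3C=CC(=O)C=C3)c3cc(O)cc(O)c32)cc1 | intermediate (not isolated)
14 | ampelopsin B ring-A pivalate: (S) at dihydrofuran C2, (S) at dihydrofuran C3, (S) at the CH(aryl) of the seven-membered ring; pivalate on the 4-oxyphenyl of that CH | CC(C)(C)C(=O)Oc1ccc([C@@H]2Cc3cc(O)cc4c3[C@H](c3cc(O)cc(O)c32)[C@@H](c2ccc(O)cc2)O4)cc1 | intermediate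
15 | ampelopsin B, (S,S,S) as above, trans-2,3-disubstituted dihydrofuran | Oc1ccc([C@@H]2Cc3cc(O)cc4c3[C@H](c3cc(O)cc(O)c32)[C@@H](c2ccc(O)cc2)O4)cc1 | target

**Step count and risks**

Total steps: 8. Longest linear sequence: 8 steps (1 and 2 to 15).

Steps most likely to fail:

Step 7. The ring-closing C–C bond formation may lose to intermolecular phenol coupling or over-oxidation of the product, or it may proceed with poor facial selectivity at the ring-fusion carbon. The fallback uses known polar chemistry, sets out from triflate 9 and comes back at 14. It brings in the carbon that must bond to ring B at the ketone oxidation level, so no oxidation is needed.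
- Carbonylative Stille coupling of 9 with tributyl(4-methoxybenzyl)stannane (CO 1 atm, PdCl2(dppf), LiCl, DMF, 80 °C) gives the aryl benzyl ketone F1.
- Brønsted acid cyclodehydration (CF3SO3H, CH2Cl2, 0 °C: intramolecular Friedel–Crafts hydroxyalkylation of ring B at the ketone, then loss of water) closes the seven-membered ring as the exocyclic 4-methoxybenzylidene compound F2.
- BBr3 (CH2Cl2, −78 to 0 °C) frees the five phenols to give the benzylidene pentaphenol F3.
- TsOH in MeCN at rt protonates the ring carbon of the benzylidene, and the para-hydroxybenzyl cation is trapped by the ortho OH of ring B to give 14. Protonation and ring closure are reversible here, so the ring-fusion centre is expected to settle in the more stable arrangement with the dihydrofuran aryl groups trans.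

Step 2. Enantioselectivity may be low because the acid binds far from the reacting carbon, the quinone methide may tautomerise to the stilbene before it is trapped, and some attack para to the OH of 5 may occur. The fallback sets out from 4 and 5 and comes back at 7; the stereocentre then comes from resolution instead of catalyst control. The same Friedel–Crafts reaction is run with the achiral acid diphenyl phosphate (10 mol %, CH2Cl2, 0 °C, excess 5) to give the racemic bisphenol F4. The enantiomers are separated by preparative chromatography on a chiral stationary phase (amylose tris(3,5-dimethylphenylcarbamate), CO2/MeOH), and the (S) enantiomer is 7.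

Step 6. The pivalate may be lost by acyl cleavage during the fivefold demethylation, which would erase the only difference between ring A and the other phenols. The fallback sets out from 11 and comes back at 15. It exchanges the ester for a sulfonate that BBr3 does not attack.
- K2CO3 in MeOH/THF at rt removes the pivalate to give the ring-A phenol F5.
- MsCl/Et3N (CH2Cl2, 0 °C) gives the ring-A mesylate F6.
- BBr3 (CH2Cl2, −78 °C to rt) gives the pentaphenol mesylate F7.
- The anodic cyclisation under the conditions of step 7 gives, through the quinone methide mesylate F8, the ampelopsin B ring-A mesylate F9.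
- KOH in degassed MeOH/H2O (50 °C, argon), then dilute HCl, cleaves the aryl mesylate to 15.

**Further compounds**

F1 | step 7 | 4-[(S)-1-{2,4-dimethoxy-6-[(4-methoxyphenyl)acetyl]phenyl}-2-(3,5-dimethoxyphenyl)ethyl]phenyl pivalate | CC(C)(C)C(=O)Oc1ccc([C@H](Cc2cc(OC)cc(OC)c2)c2c(C(=O)Cc3ccc(OC)cc3)cc(OC)cc2OC)cc1
F2 | step 7 | seven-membered-ring 4-methoxybenzylidene compound, (S) at CH(4-pivaloyloxyphenyl), four OMe on rings B and C | CC(C)(C)C(=O)Oc1ccc([C@@H]2Cc3cc(OC)cc(OC)c3C(=Cc3ccc(OC)cc3)c3cc(OC)cc(OC)c32)cc1
F3 | step 7 | seven-membered-ring 4-hydroxybenzylidene pentaphenol, (S) at CH(4-pivaloyloxyphenyl) | CC(C)(C)C(=O)Oc1ccc([C@@H]2Cc3cc(O)cc(O)c3C(=Cc3ccc(O)cc3)c3cc(O)cc(O)c32)cc1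
F4 | step 2 | racemic 2-[2-(3,5-dimethoxyphenyl)-1-(4-hydroxyphenyl)ethyl]-3,5-dimethoxyphenol | COc1cc(CC(c2ccc(O)cc2)c2c(O)cc(OC)cc2OC)cc(OC)c1
F5 | step 6 | 4-[(S)-1-{2,4-dimethoxy-6-[(E)-4-methoxystyryl]phenyl}-2-(3,5-dimethoxyphenyl)ethyl]phenol | Oc1ccc([C@H](Cc2cc(OC)cc(OC)c2)c2c(/C=C/c3ccc(OC)cc3)cc(OC)cc2OC)cc1
F6 | step 6 | 4-[(S)-1-{2,4-dimethoxy-6-[(E)-4-methoxystyryl]phenyl}-2-(3,5-dimethoxyphenyl)ethyl]phenyl methanesulfonate | CS(=O)(=O)Oc1ccc([C@H](Cc2cc(OC)cc(OC)c2)c2c(/C=C/c3ccc(OC)cc3)cc(OC)cc2OC)cc1
F7 | step 6 | 4-[(S)-1-{2,4-dihydroxy-6-[(E)-4-hydroxystyryl]phenyl}-2-(3,5-dihydroxyphenyl)ethyl]phenyl methanesulfonate | CS(=O)(=O)Oc1ccc([C@H](Cc2cc(O)cc(O)c2)c2c(/C=C/c3ccc(O)cc3)cc(O)cc2O)cc1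
F8 | step 6 | seven-membered-ring quinone methide, ring-A mesylate analogue of 13 (not isolated) | CS(=O)(=O)Oc1ccc([C@@H]2Cc3cc(O)cc(O)c3[C@@H](C=C3C=CC(=O)C=C3)c3cc(O)cc(O)c32)cc1
F9 | step 6 | ampelopsin B ring-A methanesulfonate, (S,S,S) | CS(=O)(=O)Oc1ccc([C@@H]2Cc3cc(O)cc4c3[C@H](c3cc(O)cc(O)c32)[C@@H](c2ccc(O)cc2)O4)cc1
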